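The route rests on disconnecting the δ-lactone at C19: the C4–C19 and O–C19 bonds are made together by inserting carbon monoxide between the C20 hydroxyl and a C4 exocyclic methylene. The key step exploits the 1,3-cis-diaxial relation across ring A between C20 on C10 and C19 on C4, so a palladium-bound C20–O–C(=O) arm can only reach the β face of C4. In one operation it closes the lactone ring and sets the quaternary C4 stereocentre with its methyl group. The precursor is the trans-fused tricyclic C7 ketone with a free C20 alcohol, a C4 methylene and the C11/C14 phenols masked as isopropyl ethers, built by asymmetric conjugate arylation, enolate alkylation and Friedel–Crafts closure of ring B.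

Key step: step 14

Remark: abietane numbering (C1–C20) is used throughout, also for the ring atoms of the monocyclic intermediates. The sense of induction in step 9 is assumed to follow that of the parent 3-methylcyclohex-2-enone reaction. Compounds 11 and 12 are racemic and lose their stereocentre within step 7.

Step 1
Reactants: 1 2-isopropylphenol
Product: 2 1-isopropyl-2-methoxybenzene
Conditions: MeI, K2CO3, acetone, reflux
Reagents that add atoms: iodomethane CI
Why: Williamson O-methylation of the phenoxide, which has no competing nucleophilic site.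

Step 2
Reactants: 2 1-isopropyl-2-methoxybenzene
Product: 5 3-isopropyl-2-methoxyphenol, via aryllithium 3 (not isolated), via dimethyl arylboronate 4 (not isolated)
Conditions: n-BuLi, TMEDA, Et2O, 0 °C → rt; B(OMe)3, −78 °C → rt; H2O2, AcOH, 0 °C
Reagents that add atoms: hydrogen peroxide OO
Why: Directed ortho-metalation places lithium at the only free position ortho to the methoxy group (the future C11), and borylation followed by oxidative boron-to-oxygen migration turns the C–Li bond into C–OH.

Step 3
Reactants: 5 3-isopropyl-2-methoxyphenol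
Product: 6 6-bromo-3-isopropyl-2-methoxyphenol
Conditions: Br2, t-BuNH2, toluene, −78 °C → rt
Reagents that add atoms: bromine BrBr
Why: Amine-mediated ortho-selective bromination of a phenol (delivery from the N-bromoamine hydrogen-bonded to the phenol) should place bromine at the free ortho position (future C9), the para position being flanked by the isopropyl group.

Step 4
Reactants: 6 6-bromo-3-isopropyl-2-methoxyphenol
Product: 7 2-bromo-5-isopropyl-6-methoxy-1,4-benzoquinone
Conditions: ON(SO3K)2, KH2PO4, H2O/acetone, 0 °C → rt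
Reagents that add atoms: potassium nitrosodisulfonate [K+].[K+].[O]N(S(=O)(=O)[O-])S(=O)(=O)[O-]
Why: Teuber oxidation; the phenoxyl radical is trapped at the free para carbon (future C14, both ortho positions being blocked) and loss of imidodisulfonate gives the para-quinone.

Step 5
Reactants: 7 2-bromo-5-isopropyl-6-methoxy-1,4-benzoquinone
Product: 8 2-bromo-5-isopropyl-6-methoxybenzene-1,4-diol
Conditions: Na2S2O4, EtOAc/H2O, rt, argon
Reagents that add atoms: none
Why: Dithionite reduction of a quinone to its hydroquinone, which leaves the aryl bromide untouched.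

Step 6
Reactants: 8 2-bromo-5-isopropyl-6-methoxybenzene-1,4-diol
Product: 9 1-bromo-2,5-diisopropoxy-4-isopropyl-3-methoxybenzene
Conditions: 2-bromopropane (excess), Cs2CO3, DMF, 60 °C, argon
Reagents that add atoms: 2-bromopropane CC(C)Br
Why: Williamson etherification (SN2) of both caesium phenoxides, which sets the C11/C14 isopropyl ethers apart from the C12 methyl ether for the final deprotection.

Step 7
Reactants: 10 3-ethoxycyclohex-2-en-1-one
Product: 13 3-(hydroxymethyl)cyclohex-2-en-1-one, via Grignard adduct 11 (not isolated), via diol 12 (not isolated)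
Conditions: (i-PrO)Me2SiCH2MgCl (from ClCH2SiMe2(O-i-Pr) and Mg), THF, 0 °C; then KF, KHCO3, 30% H2O2, MeOH/THF, rt; then Na2S2O3, 1 M HCl, rt
Reagents that add atoms: [isopropoxy(dimethyl)silyl]methylmagnesium chloride CC(C)O[Si](C)(C)C[Mg]Cl; hydrogen peroxide OO
Why: 1,2-Addition of the silylmethyl Grignard reagent to the vinylogous ester, Tamao oxidation of the C–Si bond before any acid is added, and acid-induced Stork–Danheiser transposition with loss of ethanol give the β-hydroxymethyl enone.

Step 8
Reactants: 13 3-(hydroxymethyl)cyclohex-2-en-1-one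
Product: 14 3-{[tert-butyl(diphenyl)silyl]oxymethyl}cyclohex-2-en-1-one
Conditions: TBDPSCl, imidazole, CH2Cl2, 0 °C → rt
Reagents that add atoms: tert-butylchlorodiphenylsilane CC(C)(C)[Si](Cl)(c1ccccc1)c1ccccc1
Why: Silylation of the primary alcohol; the tert-butyldiphenylsilyl ether is chosen because it should survive the organometallic steps and trifluoroacetic acid and is later removed by fluoride without acid.

Step 9
Reactants: 9 1-bromo-2,5-diisopropoxy-4-isopropyl-3-methoxybenzene; 14 3-{[tert-butyl(diphenyl)silyl]oxymethyl}cyclohex-2-en-1-one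
Product: 18 tert-butyl{[(1R)-1-(2,5-diisopropoxy-4-isopropyl-3-methoxyphenyl)-3-(trimethylsilyloxy)cyclohex-2-en-1-yl]methoxy}diphenylsilane, via aryllithium 15 (not isolated), via aryldimethylalane 16 (not isolated), via aluminium enolate 17 (not isolated)
Conditions: 9, n-BuLi, Et2O, −78 °C; Me2AlCl, −78 °C → rt; then 14, Cu(O2CC4H3S) (copper thiophene-2-carboxylate, 10 mol %), Ph2P–N[CH(CH3)(2-naphthyl)]2 (11 mol %), Et2O, −20 °C; TMSOTf, −20 °C → rt
Reagents that add atoms: trimethylsilyl trifluoromethanesulfonate C[Si](C)(C)OS(=O)(=O)C(F)(F)F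
Why: Copper-catalysed asymmetric conjugate addition of an aryl(dimethyl)alane to a β-substituted cyclohexenone transfers the aryl group to one enone face under control of the chiral phosphinamine ligand (the enantiomer that gives (S)-3-aryl-3-methylcyclohexanones from 3-methylcyclohex-2-enone, which corresponds to the (R)-C10 centre here), and O-silylation of the aluminium enolate stores the C4–C5 enolate regiochemistry.

Step 10
Reactants: 18 silyl enol ether from step 9; 19 tert-butyl bromoacetate
Product: 21 tert-butyl 2-[(1R,2R)-2-(2,5-diisopropoxy-4-isopropyl-3-methoxyphenyl)-2-{[tert-butyl(diphenyl)silyl]oxymethyl}-6-oxocyclohexyl]acetate, via lithium enolate 20 (not isolated)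
Conditions: MeLi, THF, 0 °C; then 19, DMPU, −78 → −20 °C
Reagents that add atoms: none
Why: Methyllithium cleaves the silyl enol ether to the regiodefined lithium enolate, and its SN2 alkylation at C5 (enolate alkylation) is expected to occur by axial attack anti to the pseudoaxial aryl group on the neighbouring quaternary C10, which puts C6 trans to the aryl group and cis to C20 as the trans ring fusion requires.

Step 11
Reactants: 21 keto ester from step 10
Product: 24 (5R,10R)-20-[tert-butyl(diphenyl)silyl]oxy-11,14-diisopropoxy-12-methoxy-18,19-dinorabieta-8,11,13-triene-4,7-dione (trans-fused; 5α-H), via carboxylic acid 22 (not isolated), via mixed anhydride 23 (not isolated)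
Conditions: TFA, CH2Cl2, 0 °C → rt; then TFAA, 0 °C → rt
Reagents that add atoms: none
Why: Acidolysis of the tert-butyl ester and activation as the mixed trifluoroacetic anhydride lead to intramolecular Friedel–Crafts acylation at C8, the only free arene position and one activated by the ortho C14 and para C12 ether groups, which closes six-membered ring B without creating a new stereocentre.

Step 12
Reactants: 24 diketone from step 11
Product: 25 (5S,10R)-20-[tert-butyl(diphenyl)silyl]oxy-11,14-diisopropoxy-12-methoxy-19-norabieta-4(18),8,11,13-tetraen-7-one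
Conditions: Ph3PCH3Br, KOtBu (slight deficit), toluene, 0 °C → rt
Reagents that add atoms: methyltriphenylphosphonium bromide C[P+](c1ccccc1)(c1ccccc1)c1ccccc1.[Br-]
Why: Wittig methylenation with the non-stabilised ylide is expected to select the aliphatic C4 ketone (open on its α face) over the conjugated C7 aryl ketone flanked by the C14 isopropoxy group, and at this temperature it should not epimerise C5.

Step 13
Reactants: 25 silyl ether from step 12
Product: 26 (5S,10R)-20-hydroxy-11,14-diisopropoxy-12-methoxy-19-norabieta-4(18),8,11,13-tetraen-7-one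
Conditions: TBAF, THF, rt → 40 °C
Reagents that add atoms: none
Why: Fluoride-induced desilylation frees the axial C20 alcohol under non-acidic conditions, so the exocyclic alkene can neither migrate nor be attacked by the hydroxyl group.

Step 14
Reactants: 26 alkenol from step 13; 27 carbon monoxide
Product: 28 (4S,5R,10R)-11,14-diisopropoxy-12-methoxy-7-oxoabieta-8,11,13-trien-19,20-olide
Conditions: Pd(OAc)2 (10 mol %), 1,4-bis(diphenylphosphino)butane (12 mol %), CO (20 bar), HCO2H (2 equiv), toluene, 100 °C
Reagents that add atoms: none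
Why: Proposed new method: Pd(OAc)2 with the diphosphine is reduced in the flask to zerovalent palladium, which adds formic acid to give a hydride of divalent palladium; CO binds, the C20 hydroxyl attacks it (formate takes the proton), and the resulting C20–O–C(=O)–Pd–H species inserts the C4 methylene syn into its Pd–C bond, so that C19 bonds to C4 and palladium sits on the former methylene carbon, a neopentyl centre without β-hydrogen, from which C–H reductive elimination gives the C4 methyl group and returns zerovalent palladium. The closest known reaction type is the palladium-catalysed cyclocarbonylation (intramolecular hydroalkoxycarbonylation) of alkenols to lactones, supported by the alkoxycarbonylpalladation that opens the palladium-catalysed dicarbonylation of butenols; closure onto a fully substituted carbon has not been shown. The lactone ring (C19, O, C20, C10, C5, C4) closes in the 6-exo-trig mode. The C4 stereocentre is set by the tether, because the axial C20 arm on the β face of ring A can deliver C19 only to the β face of C4, which makes C19 β and the methyl group α. The selectivity needed is alkoxycarbonyl-first exo closure over hydride-first anti-Markovnikov carbonylation (seven-membered lactone), over attack of the hydroxyl oxygen on the alkene (4,20-ether) and over alkene migration into ring A; the fixed 1,3-diaxial distance between C20–OH and C4, the chelating diphosphine, the non-polar solvent and only a small excess of formic acid are what should secure it.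

Step 15
Reactants: 28 lactone from step 14
Product: 29 (4S,5R,10R)-11,14-dihydroxy-12-methoxy-7-oxoabieta-8,11,13-trien-19,20-olide (CNP0159814.2)
Conditions: BCl3, CH2Cl2, −78 → 0 °C; then degassed MeOH/H2O, argon
Reagents that add atoms: none
Why: Lewis acid dealkylation; BCl3 cleaves the two secondary (isopropyl) aryl ethers far faster than the C12 methyl ether, which has no ortho carbonyl group to assist its cleavage, while lactone and ketone survive and the oxygen-free work-up protects the hydroquinone.

Compound list
1 | 2-isopropylphenol | CC(C)c1ccccc1O | starting material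
2 | 1-isopropyl-2-methoxybenzene | COc1ccccc1C(C)C | intermediate
3 | (3-isopropyl-2-methoxyphenyl)lithium | [Li]c1cccc(C(C)C)c1OC | intermediate
4 | dimethyl (3-isopropyl-2-methoxyphenyl)boronate | COB(OC)c1cccc(C(C)C)c1OC | intermediate
5 | 3-isopropyl-2-methoxyphenol | COc1c(O)cccc1C(C)C | intermediate
6 | 6-bromo-3-isopropyl-2-methoxyphenol | COc1c(O)c(Br)ccc1C(C)C | intermediate
7 | 2-bromo-5-isopropyl-6-methoxy-1,4-benzoquinone | COC1=C(C(C)C)C(=O)C=C(Br)C1=O | intermediate
8 | 2-bromo-5-isopropyl-6-methoxybenzene-1,4-diol | COc1c(O)c(Br)cc(O)c1C(C)C | intermediate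
9 | 1-bromo-2,5-diisopropoxy-4-isopropyl-3-methoxybenzene | COc1c(OC(C)C)c(Br)cc(OC(C)C)c1C(C)C | intermediate
10 | 3-ethoxycyclohex-2-en-1-one | CCOC1=CC(=O)CCC1 | starting material
11 | 3-ethoxy-1-{[isopropoxy(dimethyl)silyl]methyl}cyclohex-2-en-1-ol (racemic) | CCOC1=CC(O)(C[Si](C)(C)OC(C)C)CCC1 | intermediate
12 | 3-ethoxy-1-(hydroxymethyl)cyclohex-2-en-1-ol (racemic) | CCOC1=CC(O)(CO)CCC1 | intermediate
13 | 3-(hydroxymethyl)cyclohex-2-en-1-one | OCC1=CC(=O)CCC1 | intermediate
14 | 3-{[tert-butyl(diphenyl)silyl]oxymethyl}cyclohex-2-en-1-one | CC(C)(C)[Si](OCC1=CC(=O)CCC1)(c1ccccc1)c1ccccc1 | intermediate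
15 | (2,5-diisopropoxy-4-isopropyl-3-methoxyphenyl)lithium | [Li]c1cc(OC(C)C)c(C(C)C)c(OC)c1OC(C)C | intermediate
16 | (2,5-diisopropoxy-4-isopropyl-3-methoxyphenyl)dimethylalane | C[Al](C)c1cc(OC(C)C)c(C(C)C)c(OC)c1OC(C)C | intermediate
17 | dimethylaluminium C4–C5 enolate of the (R)-3-aryl-3-(silyloxymethyl)cyclohexanone | C[Al](C)OC1=C[C@](c2cc(OC(C)C)c(C(C)C)c(OC)c2OC(C)C)(CO[Si](c2ccccc2)(c2ccccc2)C(C)(C)C)CCC1 | intermediate
18 | tert-butyl{[(1R)-1-(2,5-diisopropoxy-4-isopropyl-3-methoxyphenyl)-3-(trimethylsilyloxy)cyclohex-2-en-1-yl]methoxy}diphenylsilane | C[Si](C)(C)OC1=C[C@](c2cc(OC(C)C)c(C(C)C)c(OC)c2OC(C)C)(CO[Si](c2ccccc2)(c2ccccc2)C(C)(C)C)CCC1 | intermediate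
19 | tert-butyl bromoacetate | BrCC(=O)OC(C)(C)C | starting material
20 | lithium C4–C5 enolate of the (R)-3-aryl-3-(silyloxymethyl)cyclohexanone | [Li]OC1=C[C@](c2cc(OC(C)C)c(C(C)C)c(OC)c2OC(C)C)(CO[Si](c2ccccc2)(c2ccccc2)C(C)(C)C)CCC1 | intermediate
21 | tert-butyl 2-[(1R,2R)-2-(2,5-diisopropoxy-4-isopropyl-3-methoxyphenyl)-2-{[tert-butyl(diphenyl)silyl]oxymethyl}-6-oxocyclohexyl]acetate | CC(C)(C)OC(=O)C[C@@H]1[C@](c2cc(OC(C)C)c(C(C)C)c(OC)c2OC(C)C)(CO[Si](c2ccccc2)(c2ccccc2)C(C)(C)C)CCCC1=O | intermediate
22 | 2-[(1R,2R)-2-(2,5-diisopropoxy-4-isopropyl-3-methoxyphenyl)-2-{[tert-butyl(diphenyl)silyl]oxymethyl}-6-oxocyclohexyl]acetic acid | OC(=O)C[C@@H]1[C@](c2cc(OC(C)C)c(C(C)C)c(OC)c2OC(C)C)(CO[Si](c2ccccc2)(c2ccccc2)C(C)(C)C)CCCC1=O | intermediate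
23 | mixed anhydride of acid 22 with trifluoroacetic acid | O=C(OC(=O)C(F)(F)F)C[C@@H]1[C@](c2cc(OC(C)C)c(C(C)C)c(OC)c2OC(C)C)(CO[Si](c2ccccc2)(c2ccccc2)C(C)(C)C)CCCC1=O | intermediate
24 | (5R,10R)-20-[tert-butyl(diphenyl)silyl]oxy-11,14-diisopropoxy-12-methoxy-18,19-dinorabieta-8,11,13-triene-4,7-dione (5α-H, 10β-CH2OSi) | COc1c(OC(C)C)c2c(c(OC(C)C)c1C(C)C)C(=O)C[C@@H]1[C@]2(CO[Si](c3ccccc3)(c3ccccc3)C(C)(C)C)CCCC1=O | intermediate
25 | (5S,10R)-20-[tert-butyl(diphenyl)silyl]oxy-11,14-diisopropoxy-12-methoxy-19-norabieta-4(18),8,11,13-tetraen-7-one (5α-H) | COc1c(OC(C)C)c2c(c(OC(C)C)c1C(C)C)C(=O)C[C@@H]1[C@]2(CO[Si](c3ccccc3)(c3ccccc3)C(C)(C)C)CCCC1=C | intermediate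
26 | (5S,10R)-20-hydroxy-11,14-diisopropoxy-12-methoxy-19-norabieta-4(18),8,11,13-tetraen-7-one (5α-H, 10β-CH2OH) | COc1c(OC(C)C)c2c(c(OC(C)C)c1C(C)C)C(=O)C[C@@H]1[C@]2(CO)CCCC1=C | intermediate
27 | carbon monoxide | [C-]#[O+] | starting material
28 | (4S,5R,10R)-11,14-diisopropoxy-12-methoxy-7-oxoabieta-8,11,13-trien-19,20-olide (4α-CH3, 5α-H) | COc1c(OC(C)C)c2c(c(OC(C)C)c1C(C)C)C(=O)C[C@@H]1[C@]23CCC[C@]1(C)C(=O)OC3 | intermediate
29 | (4S,5R,10R)-11,14-dihydroxy-12-methoxy-7-oxoabieta-8,11,13-trien-19,20-olide | COc1c(O)c2c(c(O)c1C(C)C)C(=O)C[C@@H]1[C@]23CCC[C@]1(C)C(=O)OC3 | target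

Total step count: 15. Longest linear sequence: 13 steps (steps 1–6 and 9–15; steps 7 and 8 form the side branch).

Steps most likely to fail

Step 14 (the one step labelled as a new method). What may go wrong:
- the hydride on palladium may add to the alkene first and place palladium on the terminal carbon, which leads to the seven-membered lactone;
- formic acid may esterify the C20 alcohol;
- acid or palladium may make the hydroxyl oxygen add to the alkene (4,20-ether);
- the double bond may migrate into ring A.

Fallback with known chemistry, which sets out from diketone 24 and comes back at lactone 28: Wittig reaction of 24 with Ph3P=CHOMe (from Ph3PCH2OMe chloride and KOtBu, THF) should give the C4 methoxymethylene enol ether F1, with the same preference for the C4 ketone as in step 12. Aqueous HCl in THF would hydrolyse it to the C4 carbaldehyde F2 as a mixture of C4 epimers. Its potassium enolate (KOtBu, one equivalent, THF, 0 °C, then MeI) should take up the methyl group on the α face, away from the axial C20 substituent, to give the 4α-methyl-4β-formyl compound F3, the classical way to an axial C19 carbonyl group. TBAF would free the C20 alcohol, which closes onto the axial aldehyde as the 19,20-lactol F4, and Ag2CO3 on Celite (toluene, reflux) would oxidise the lactol to 28.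

Step 9. What may go wrong: slow transfer of the fully substituted, ortho-alkoxy aryl group to a β-carbon that already bears a bulky silyloxymethyl group, transfer of methyl in place of aryl, or weak enantiofacial discrimination. Fallback, which gives up asymmetric catalysis for resolution, sets out from 9 and 14 and comes back at 21: bromide 9 is converted with Mg in THF into the aryl Grignard reagent F5, which adds to 14 with CuBr·SMe2 (catalytic) and TMSCl at −40 °C to give the silyl enol ether as the racemate, that is 18 together with the enantiomer of 18 F6. The conditions of step 10 then give, via 20 and the enantiomeric lithium enolate F7, racemic keto ester, that is 21 and the enantiomer of 21 F8, which are separated by preparative chromatography on a chiral stationary phase.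

Step 10. What may go wrong: poor facial selectivity of the alkylation, or enolate equilibration, so that the C5 epimer leading to the cis ring fusion forms. Fallback, which sets C5 by hydrogenation instead of alkylation, sets out from 18 and comes back at 24: the alkylation is run as in step 10 and the product is used as the mixture of 21 and the C5-epimeric keto ester F9. Under the conditions of step 11, F9 passes through the epimeric acid F10 and the epimeric mixed anhydride F11 to the cis-fused diketone F12, which accompanies 24. DDQ (dioxane, 80 °C) dehydrogenates both diketones to the 5-ene-4,7-dione F13, which no longer has a C5 stereocentre. Hydrogenation (H2, Pd/C, EtOAc) should then add hydrogen to the α face, opposite the C20 substituent on C10, and return trans-fused 24.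

Further compounds
F1 | step 14 | (5R,10R)-20-[tert-butyl(diphenyl)silyl]oxy-11,14-diisopropoxy-12-methoxy-4-(methoxymethylene)-18,19-dinorabieta-8,11,13-trien-7-one (E/Z mixture) | COc1c(OC(C)C)c2c(c(OC(C)C)c1C(C)C)C(=O)C[C@@H]1[C@]2(CO[Si](c3ccccc3)(c3ccccc3)C(C)(C)C)CCCC1=COC
F2 | step 14 | 20-[tert-butyl(diphenyl)silyl]oxy-11,14-diisopropoxy-12-methoxy-7-oxo-18-norabieta-8,11,13-trien-19-al (C4 epimers, 5α-H) | COc1c(OC(C)C)c2c(c(OC(C)C)c1C(C)C)C(=O)C[C@@H]1[C@]2(CO[Si](c3ccccc3)(c3ccccc3)C(C)(C)C)CCCC1C=O
F3 | step 14 | (4S,5R,10R)-20-[tert-butyl(diphenyl)silyl]oxy-11,14-diisopropoxy-12-methoxy-7-oxoabieta-8,11,13-trien-19-al (4α-CH3, 4β-CHO) | COc1c(OC(C)C)c2c(c(OC(C)C)c1C(C)C)C(=O)C[C@@H]1[C@]2(CO[Si](c3ccccc3)(c3ccccc3)C(C)(C)C)CCC[C@]1(C)C=O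
F4 | step 14 | 19,20-epoxy-19-hydroxy-11,14-diisopropoxy-12-methoxyabieta-8,11,13-trien-7-one (19,20-lactol, C19 epimers) | COc1c(OC(C)C)c2c(c(OC(C)C)c1C(C)C)C(=O)C[C@@H]1[C@]23CCC[C@]1(C)C(O)OC3
F5 | step 9 | (2,5-diisopropoxy-4-isopropyl-3-methoxyphenyl)magnesium bromide | Br[Mg]c1cc(OC(C)C)c(C(C)C)c(OC)c1OC(C)C
F6 | step 9 | enantiomer of 18, (1S)-silyl enol ether | C[Si](C)(C)OC1=C[C@@](c2cc(OC(C)C)c(C(C)C)c(OC)c2OC(C)C)(CO[Si](c2ccccc2)(c2ccccc2)C(C)(C)C)CCC1
F7 | step 9 | enantiomer of 20, (S)-lithium enolate | [Li]OC1=C[C@@](c2cc(OC(C)C)c(C(C)C)c(OC)c2OC(C)C)(CO[Si](c2ccccc2)(c2ccccc2)C(C)(C)C)CCC1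
F8 | step 9 | enantiomer of 21, (1S,2S)-keto ester | CC(C)(C)OC(=O)C[C@H]1[C@@](c2cc(OC(C)C)c(C(C)C)c(OC)c2OC(C)C)(CO[Si](c2ccccc2)(c2ccccc2)C(C)(C)C)CCCC1=O
F9 | step 10 | C5 epimer of 21, (1S,2R)-keto ester | CC(C)(C)OC(=O)C[C@H]1[C@](c2cc(OC(C)C)c(C(C)C)c(OC)c2OC(C)C)(CO[Si](c2ccccc2)(c2ccccc2)C(C)(C)C)CCCC1=O
F10 | step 10 | C5 epimer of 22, (1S,2R)-keto acid | OC(=O)C[C@H]1[C@](c2cc(OC(C)C)c(C(C)C)c(OC)c2OC(C)C)(CO[Si](c2ccccc2)(c2ccccc2)C(C)(C)C)CCCC1=O
F11 | step 10 | C5 epimer of 23, mixed anhydride | O=C(OC(=O)C(F)(F)F)C[C@H]1[C@](c2cc(OC(C)C)c(C(C)C)c(OC)c2OC(C)C)(CO[Si](c2ccccc2)(c2ccccc2)C(C)(C)C)CCCC1=O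
F12 | step 10 | C5 epimer of 24, cis-fused diketone (5β-H) | COc1c(OC(C)C)c2c(c(OC(C)C)c1C(C)C)C(=O)C[C@H]1[C@]2(CO[Si](c3ccccc3)(c3ccccc3)C(C)(C)C)CCCC1=O
F13 | step 10 | 20-[tert-butyl(diphenyl)silyl]oxy-11,14-diisopropoxy-12-methoxy-18,19-dinorabieta-5,8,11,13-tetraene-4,7-dione | COc1c(OC(C)C)c2c(c(OC(C)C)c1C(C)C)C(=O)C=C1[C@]2(CO[Si](c3ccccc3)(c3ccccc3)C(C)(C)C)CCCC1=O
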